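## Retrosynthetic overview

1. Ring numbering: C1 (acetoxy carbon), C2, C3(Me)=C4 (E), C5 (doubly allylic CH2), C6=C7(CHO), C8(CHO), C9 (side chain). Enabling feature: C6 is the β-carbon of the ring enal C6=C7–CHO and is bonded to C5, the primary end of the E-allyl unit C3=C4–C5. An enal is a β-nitro aldehyde minus HNO2, so C6 can be a nitronate carbon and C5 a π-allyl terminus.
2. Target ⇐ (acetal hydrolysis, E1cB loss of HNO2) 6-nitrocyclononene bis(dimethyl acetal) ⇐ (C5–C6, palladium-catalysed nitronate allylation) open-chain nitro allylic acetate. The nine-membered carbocycle is the only ring and is formed last.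
3. C7–C8: enamine-catalysed Michael addition to (E)-3,3-dimethoxy-1-nitropropene. This C3 linchpin brings C6, C7 and the C7 formyl carbon at the final oxidation level and sets C8.
4. C9–C1: auxiliary-controlled syn-aldol. Chiral-pool (S)-citronellic acid supplies the side chain with its stereocentre, C9 (its C2) and ring carbon C8 (its carboxyl carbon). C1–C5 with the E-alkene come from (E)-3-methylpent-2-en-4-yn-1-ol, and the C8 formyl carbon from a Wittig homologation.

Key step: step 14

Remark: elements that vanish later (enol ether geometry in 11–13, C6 in 21 and 22) are carried as mixtures and left open in the SMILES. (S)-Citronellic acid is taken as a catalogue compound (otherwise one Pinnick oxidation from (S)-citronellal).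

## Route

Step 1
Reactants: 1 (E)-3-methylpent-2-en-4-yn-1-ol
Product: 2 tert-butyldimethylsilyl ether of 1
Conditions: t-BuMe2SiCl, imidazole, CH2Cl2, 0 °C → rt
Reagents that add atoms: tert-butyldimethylsilyl chloride CC(C)(C)[Si](C)(C)Cl
Why: Standard silyl ether protection of a primary allylic alcohol, which leaves the terminal alkyne and the preformed E-alkene (later C3=C4) untouched.

Step 2
Reactants: 2 tert-butyldimethylsilyl ether of 1
Product: 4 (E)-5-[(tert-butyldimethylsilyl)oxy]-3-methylpent-3-enal, via dienylborane 3 (not isolated)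
Conditions: Cy2BH (preformed), THF, 0 °C; then H2O2, pH 7 phosphate buffer, 0 °C
Reagents that add atoms: dicyclohexylborane [BH](C1CCCCC1)C1CCCCC1 (its atoms stay only in 3); hydrogen peroxide OO
Why: Alkyne hydroboration–oxidation: the bulky dialkylborane adds syn and anti-Markovnikov to the terminal alkyne only, and buffered oxidation gives the dienol, which should tautomerise by α-protonation to the β,γ-unsaturated aldehyde.

Step 3
Reactants: 5 (S)-citronellic acid; 6 (S)-4-benzyl-1,3-thiazolidine-2-thione
Product: 7 (S)-4-benzyl-3-[(3S)-3,7-dimethyloct-6-enoyl]-1,3-thiazolidine-2-thione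
Conditions: DCC, DMAP (cat.), CH2Cl2, 0 °C → rt
Reagents that add atoms: none
Why: Steglich-type carbodiimide N-acylation, in which the chiral-pool stereocentre is β to the reacting carboxyl group and is not touched.

Step 4
Reactants: 7 N-citronelloyl thiazolidinethione; 4 (E)-5-[(tert-butyldimethylsilyl)oxy]-3-methylpent-3-enal
Product: 8 (S)-4-benzyl-3-{(2S,3R,5E)-7-[(tert-butyldimethylsilyl)oxy]-3-hydroxy-5-methyl-2-[(2S)-6-methylhept-5-en-2-yl]hept-5-enoyl}-1,3-thiazolidine-2-thione
Conditions: TiCl4 (1.05 equiv), i-Pr2NEt (1.1 equiv), 1-methyl-2-pyrrolidinone (1 equiv), CH2Cl2, 0 °C; then 4, −78 → 0 °C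
Reagents that add atoms: none
Why: Titanium-enolate syn-aldol addition of an N-acylthiazolidinethione: soft enolisation gives the Z-enolate, which adds to 4 through a non-chelated closed chair transition state on the face away from the benzyl group, so C9 and C1 are set together in the 2S,3R (syn) sense while the low temperature keeps the β,γ-unsaturated aldehyde from conjugating.

Step 5
Reactants: 8 syn-aldol adduct
Product: 9 C1-O-tert-butyldimethylsilyl ether of 8
Conditions: t-BuMe2SiOSO2CF3, 2,6-lutidine, CH2Cl2, −20 °C
Reagents that add atoms: tert-butyldimethylsilyl triflate CC(C)(C)[Si](C)(C)OS(=O)(=O)C(F)(F)F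
Why: Silyl triflate silylation of the hindered secondary alcohol blocks retro-aldol cleavage and β-elimination in the following hydride and ylide steps.

Step 6
Reactants: 9 bis-silyl imide
Product: 10 (2S,3R,5E)-3,7-bis[(tert-butyldimethylsilyl)oxy]-5-methyl-2-[(2S)-6-methylhept-5-en-2-yl]hept-5-enal
Conditions: i-Bu2AlH (1.2 equiv), CH2Cl2, −78 °C; aqueous potassium sodium tartrate work-up
Reagents that add atoms: none
Why: Partial reduction of an activated amide: the tetrahedral aluminium adduct of the thiazolidinethione is stable at −78 °C, so a single hydride transfer should give the aldehyde without over-reduction or epimerisation at C9.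

Step 7
Reactants: 10 α-branched aldehyde
Product: 11 (3R,4R,6E)-4,8-bis[(tert-butyldimethylsilyl)oxy]-1-methoxy-6-methyl-3-[(2S)-6-methylhept-5-en-2-yl]octa-1,6-diene (E/Z at C1=C2)
Conditions: MeOCH2PPh3Cl, KN(SiMe3)2, THF, −78 → 0 °C
Reagents that add atoms: (methoxymethyl)triphenylphosphonium chloride COC[P+](c1ccccc1)(c1ccccc1)c1ccccc1.[Cl-]
Why: Wittig methoxymethylenation adds the carbon that becomes the C8 formyl group, and the non-stabilised ylide should attack the aldehyde faster than it enolises it at low temperature, so C9 is kept and the enol ether geometry is irrelevant.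

Step 8
Reactants: 11 bis-silyl enol ether
Product: 12 (2E,5R,6R)-8-methoxy-3-methyl-6-[(2S)-6-methylhept-5-en-2-yl]octa-2,7-diene-1,5-diol
Conditions: n-Bu4NF, THF, rt → 40 °C
Reagents that add atoms: none
Why: Fluoride desilylation cleaves both silyl ethers in one operation, while the enol ether, which is labile only to acid, survives.

Step 9
Reactants: 12 diol
Product: 13 diacetate of 12
Conditions: Ac2O, pyridine, DMAP (cat.), CH2Cl2, rt
Reagents that add atoms: acetic anhydride CC(=O)OC(C)=O
Why: A single acetylation installs both the C1 acetate of the target and the allylic leaving group at C5 that step 14 needs.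

Step 10
Reactants: 13 diacetate enol ether
Product: 14 (2E,5R,6S)-3-methyl-6-[(2S)-6-methylhept-5-en-2-yl]-8-oxooct-2-ene-1,5-diyl diacetate
Conditions: p-TsOH·H2O (10 mol %), THF–H2O 5:1, 0 °C → rt
Reagents that add atoms: water O
Why: Acid-catalysed enol ether hydrolysis (C-protonation, addition of water, loss of methanol) is far faster than ester hydrolysis or ionisation of the primary allylic acetate, and no stereocentre is α to the new aldehyde.

Step 11
Reactants: 15 2,2-dimethoxyacetaldehyde (60 wt % in water); 16 nitromethane
Product: 17 3,3-dimethoxy-1-nitropropan-2-ol (racemic)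
Conditions: K2CO3 (cat.), MeNO2–H2O, rt
Reagents that add atoms: none
Why: Henry (nitroaldol) addition to a non-enolisable aldehyde, whose carbinol stereocentre is removed in the next step.

Step 12
Reactants: 17 nitro alcohol
Product: 18 (E)-3,3-dimethoxy-1-nitroprop-1-ene
Conditions: (CF3CO)2O, Et3N (2.1 equiv), CH2Cl2, −10 °C
Reagents that add atoms: none
Why: O-trifluoroacetylation followed by E1cB elimination should give the conjugated nitroalkene as the more stable E isomer under conditions that leave the acetal intact.

Step 13
Reactants: 14 diacetoxy aldehyde; 18 (E)-3,3-dimethoxy-1-nitroprop-1-ene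
Product: 20 (2E,5R,6R,7R,8R)-7-(dimethoxymethyl)-9,9-dimethoxy-3-methyl-6-[(2S)-6-methylhept-5-en-2-yl]-8-(nitromethyl)non-2-ene-1,5-diyl diacetate, via Michael adduct 19 (not isolated)
Conditions: (S)-2-[diphenyl(trimethylsilyloxy)methyl]pyrrolidine (10 mol %), 4-nitrophenol (10 mol %), toluene, 0 °C → rt; then HC(OMe)3, MeOH, p-TsOH·H2O (25 mol %), rt
Reagents that add atoms: trimethyl orthoformate COC(OC)OC
Why: Enamine-catalysed Michael addition of an aldehyde to a nitroalkene: the E-enamine, shielded on one face by the diphenyl(silyloxy)methyl group, attacks 18 through the open synclinal transition state, which sets C8 (R) under catalyst control and C7 in the syn sense (erased later), and the in-flask acetalisation locks the epimerisable aldehyde and shuts off retro-Michael cleavage.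

Step 14
Reactants: 20 open-chain nitro bis(dimethyl acetal) diacetate
Product: 21 (1R,3E,7R,8R,9R)-7,8-bis(dimethoxymethyl)-3-methyl-9-[(2S)-6-methylhept-5-en-2-yl]-6-nitrocyclonon-3-en-1-yl acetate (epimers at C6)
Conditions: Pd2(dba)3·CHCl3 (5 mol %), Ph2PCH2CH2PPh2 (12 mol %), Cs2CO3 (1.2 equiv), THF–DMSO 9:1, 60 °C, 20 added by syringe pump (final 1 mM)
Reagents that add atoms: none
Why: Zerovalent palladium ionises the primary allylic acetate at C5 (the homoallylic C1 acetate cannot ionise) to a π-allyl complex over C3–C5 whose C2 chain stays syn, Cs2CO3 converts the CH2NO2 group, the only acidic site now that both formyl groups are acetals, into its nitronate, and the nitronate carbon C6 attacks C5 on the face away from palladium to form the C5–C6 bond. The closest known reaction type is the Tsuji–Trost C-allylation of nitroalkanes, known between two molecules and for closing common rings, and palladium-catalysed allylic alkylation with soft carbanions is an established way to close eight- and nine-membered rings in preference to the smaller exo alternatives. The single ring formed, the nine-membered carbocycle, closes in the endo mode at the distal allyl terminus, so that C3, C4 and C5 all become ring atoms, whereas the exo alternative at C3 would give a cycloheptane with a quaternary vinyl-bearing carbon. The only new stereocentre is the nitro-bearing C6, which is not controlled, equilibrates through the nitronate and is erased in step 15, while C1, C7, C8 and C9 carry no acidic hydrogen under these conditions and stay as set. The step needs attack at C5 over C3 (secured by the fully substituted C3), C- over O-allylation (O-allyl nitronates re-ionise with palladium, the C–C bond does not), retention of the E-alkene (syn–anti exchange would need a σ-palladium bond at tertiary C3) and ring closure over oligomerisation (slow addition at high dilution, three contiguous branched centres that fold the chain). In one operation it should deliver, from an open chain, the strained E-cyclononene, the doubly allylic C5 methylene and, latent as CH–NO2 next to CH–CH(OMe)2, the C6=C7 enal.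

Step 15
Reactants: 21 6-nitrocyclononene bis(dimethyl acetal)
Product: 23 (1R,3E,6E,8R,9R)-7,8-diformyl-3-methyl-9-[(2S)-6-methylhept-5-en-2-yl]cyclonona-3,6-dien-1-yl acetate (target), via nitro dialdehyde 22 (not isolated)
Conditions: p-TsOH·H2O (20 mol %), THF–H2O 5:1, 0 °C → rt; then Et3N (1.5 equiv), 0 °C, short contact
Reagents that add atoms: water O
Why: Acid-catalysed acetal hydrolysis frees both formyl groups and the β-nitro aldehyde 22 then loses nitrous acid by E1cB elimination through the C7 enolate, the nine-membered ring with its E C3=C4 bond allowing only the cis-in-ring C6=C7 bond (E by the sequence rule) and the brief contact with a weak amine base at 0 °C sparing C8.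

## Compound list

1 | (E)-3-methylpent-2-en-4-yn-1-ol | C#C/C(C)=C/CO | starting material
2 | tert-butyldimethylsilyl ether of 1 | C#C/C(C)=C/CO[Si](C)(C)C(C)(C)C | intermediate
3 | dicyclohexyl[(1E,3E)-5-(tert-butyldimethylsilyloxy)-3-methylpenta-1,3-dienyl]borane | CC(/C=C/B(C1CCCCC1)C1CCCCC1)=C\CO[Si](C)(C)C(C)(C)C | intermediate
4 | (E)-5-[(tert-butyldimethylsilyl)oxy]-3-methylpent-3-enal | O=CC/C(C)=C/CO[Si](C)(C)C(C)(C)C | intermediate
5 | (S)-citronellic acid, (3S)-3,7-dimethyloct-6-enoic acid | C[C@@H](CCC=C(C)C)CC(=O)O | starting material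
6 | (S)-4-benzyl-1,3-thiazolidine-2-thione | S=C1N[C@@H](Cc2ccccc2)CS1 | starting material
7 | (S)-4-benzyl-3-[(3S)-3,7-dimethyloct-6-enoyl]-1,3-thiazolidine-2-thione | C[C@@H](CCC=C(C)C)CC(=O)N1[C@@H](Cc2ccccc2)CSC1=S | intermediate
8 | syn-aldol adduct (2S,3R,5E; side chain 2S) | O[C@H](C/C(C)=C/CO[Si](C)(C)C(C)(C)C)[C@@H](C(=O)N1[C@@H](Cc2ccccc2)CSC1=S)[C@@H](C)CCC=C(C)C | intermediate
9 | C1-O-silyl ether of 8 | CC(C)(C)[Si](C)(C)O[C@H](C/C(C)=C/CO[Si](C)(C)C(C)(C)C)[C@@H](C(=O)N1[C@@H](Cc2ccccc2)CSC1=S)[C@@H](C)CCC=C(C)C | intermediate
10 | (2S,3R,5E)-3,7-bis(silyloxy)-5-methyl-2-[(2S)-6-methylhept-5-en-2-yl]hept-5-enal | CC(C)(C)[Si](C)(C)O[C@H](C/C(C)=C/CO[Si](C)(C)C(C)(C)C)[C@@H](C=O)[C@@H](C)CCC=C(C)C | intermediate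
11 | methyl enol ether of the homologated aldehyde, bis-silyl (E/Z mixture) | CC(C)(C)[Si](C)(C)O[C@H](C/C(C)=C/CO[Si](C)(C)C(C)(C)C)[C@@H](C=COC)[C@@H](C)CCC=C(C)C | intermediate
12 | (2E,5R,6R)-8-methoxy-3-methyl-6-[(2S)-6-methylhept-5-en-2-yl]octa-2,7-diene-1,5-diol | O[C@H](C/C(C)=C/CO)[C@@H](C=COC)[C@@H](C)CCC=C(C)C | intermediate
13 | diacetate of 12 | CC(=O)O[C@H](C/C(C)=C/COC(C)=O)[C@@H](C=COC)[C@@H](C)CCC=C(C)C | intermediate
14 | (2E,5R,6S)-3-methyl-6-[(2S)-6-methylhept-5-en-2-yl]-8-oxooct-2-ene-1,5-diyl diacetate | CC(=O)O[C@H](C/C(C)=C/COC(C)=O)[C@@H](CC=O)[C@@H](C)CCC=C(C)C | intermediate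
15 | 2,2-dimethoxyacetaldehyde | COC(OC)C=O | starting material
16 | nitromethane | C[N+](=O)[O-] | starting material
17 | 3,3-dimethoxy-1-nitropropan-2-ol (racemic) | COC(OC)C(O)C[N+](=O)[O-] | intermediate
18 | (E)-3,3-dimethoxy-1-nitroprop-1-ene | COC(OC)/C=C/[N+](=O)[O-] | intermediate
19 | (2E,5R,6R,7R,8R)-7-formyl-9,9-dimethoxy-3-methyl-6-[(2S)-6-methylhept-5-en-2-yl]-8-(nitromethyl)non-2-ene-1,5-diyl diacetate | CC(=O)O[C@H](C/C(C)=C/COC(C)=O)[C@@H]([C@@H](C=O)[C@H](C[N+](=O)[O-])C(OC)OC)[C@@H](C)CCC=C(C)C | intermediate
20 | bis(dimethyl acetal) of 19 | CC(=O)O[C@H](C/C(C)=C/COC(C)=O)[C@@H]([C@@H](C(OC)OC)[C@H](C[N+](=O)[O-])C(OC)OC)[C@@H](C)CCC=C(C)C | intermediate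
21 | (1R,3E,7R,8R,9R)-7,8-bis(dimethoxymethyl)-3-methyl-9-[(2S)-6-methylhept-5-en-2-yl]-6-nitrocyclonon-3-en-1-yl acetate (C6 epimers) | CC(=O)O[C@@H]1C/C(C)=C/CC([N+](=O)[O-])[C@H](C(OC)OC)[C@H](C(OC)OC)[C@H]1[C@@H](C)CCC=C(C)C | intermediate
22 | (1R,3E,7R,8R,9R)-7,8-diformyl-3-methyl-9-[(2S)-6-methylhept-5-en-2-yl]-6-nitrocyclonon-3-en-1-yl acetate (C6 epimers) | CC(=O)O[C@@H]1C/C(C)=C/CC([N+](=O)[O-])[C@H](C=O)[C@H](C=O)[C@H]1[C@@H](C)CCC=C(C)C | intermediate
23 | (1R,3E,6E,8R,9R)-7,8-diformyl-3-methyl-9-[(2S)-6-methylhept-5-en-2-yl]cyclonona-3,6-dien-1-yl acetate | CC(=O)O[C@@H]1C/C(C)=C/C/C=C(/C=O)[C@H](C=O)[C@H]1[C@@H](C)CCC=C(C)C | target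

## Step count and risks

Total step count: 15. Longest linear sequence: 12 steps (steps 1, 2, 4–10, 13–15, from 1 to 23).

Steps most likely to fail:

1. Step 14. Ring closure may be outrun by β-hydride loss from the π-allyl complex, by syn–anti isomerisation of the allyl unit during a slow closure, or by oligomerisation. The fallback removes the rotational freedom of the open chain with a temporary ring.
   - It sets out from crude 19. Camphorsulfonic acid in MeOH without orthoformate should isomerise the acetal aldehyde to the cis-3,4-disubstituted 2,5-dimethoxytetrahydrofuran F1. In F1 the nitromethyl group and the C9 chain sit cis on a five-membered ring, as follows from the syn Michael adduct.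
   - The palladium-catalysed closure on this folded substrate should give the cis-fused tetrahydrofuran-annulated nitrocyclononene F2.
   - Aqueous acid opens F2 to 22, where the route is rejoined.

2. Step 15. Possible failures are acid-induced transannular cyclisation of the E-cyclononene, Paal–Knorr-type cyclodehydration of the 1,4-dialdehyde, and base-induced epimerisation at C8. The fallback avoids Brønsted acid altogether.
   - It sets out from 21. Et3SiOSO2CF3 and 2,6-lutidine in CH2Cl2 at 0 °C should convert both aldehyde acetals into lutidinium salts, which added water cleaves at weakly basic pH.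
   - The lutidine present then serves as the base for the loss of nitrous acid, so the route is rejoined at 23 without any new isolated compound.

3. Step 13. Possible failures are slow enamine formation and turnover with the heavily β-branched aldehyde, a mismatch between catalyst and the resident C9 centre that erodes facial selectivity, and polymerisation of the nitroalkene. The fallback replaces catalysis by a preformed stoichiometric chiral enamine.
   - It sets out from 14, which is condensed with (S)-2-(methoxymethyl)pyrrolidine over molecular sieves to the E-enamine F3.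
   - F3 is added to 18 in Et2O at low temperature, with the same face expected to be shielded, and is hydrolysed with aqueous acetic acid to 19, where the route is rejoined.

## Further compounds

F1 | step 14 | cis-3,4-disubstituted 2,5-dimethoxytetrahydrofuran isomer of 19 (anomer mixture) | COC1OC(OC)[C@@H](C[N+](=O)[O-])[C@H]1[C@@H]([C@@H](C)CCC=C(C)C)[C@@H](C/C(C)=C/COC(C)=O)OC(C)=O
F2 | step 14 | cis-fused 2,5-dimethoxytetrahydrofuran-annulated 6-nitrocyclononenyl acetate (anomer and C6 epimer mixture) | CC(=O)O[C@@H]1C/C(C)=C/CC([N+](=O)[O-])[C@@H]2C(OC)OC(OC)[C@@H]2[C@H]1[C@@H](C)CCC=C(C)C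
F0 | step 15 | none | none
F3 | step 13 | E-enamine of 14 with (S)-2-(methoxymethyl)pyrrolidine | CC(=O)O[C@H](C/C(C)=C/COC(C)=O)[C@@H](/C=C/N1CCC[C@H]1COC)[C@@H](C)CCC=C(C)C
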